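At late times I read one thing from a run: how much of the consumed substrate stands as target. Winter's last row gives 79.7%. I call this the target share, target per substrate consumed, the selectivity. Target is then the share times the fraction consumed.

in all of them: free catalyst 64 µM

| run | substrate | partner | remark | time |
|---|---|---|---|---|
| winter | 0.064 M | 0.0704 M | run made earlier |  |
| dawn | 0.032 M | 0.0704 M | run made earlier |  |
| midnight | 0.048 M | 0.0704 M | run made earlier |  |
| autumn | 0.064 M | 0.11 M | run made earlier |  |
| alder | 0.064 M | 0.0704 M | everything together at the start | 15 h |
| ash | 0.064 M (fed, over 12 h) | 0.0704 M | all else is in the flask from the start; the feed brings no volume worth counting | 15 h |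
| cedar | 0.064 M (in portions, 5, over 12 h) | 0.0704 M | first portion at the start, last at 12 h | 15 h |
| maple | 0.064 M | 0.0704 M (fed, over 12 h) | all else is in the flask from the start; the feed brings no volume worth counting | 15 h |

- winter (time / h: target / %, substrate / %): 4.00: 25.8, 69.9; 8.00: 44.0, 45.7; 12.0: 57.5, 26.8; 15.0: 65.6, 17.7
- dawn (time / h: target / %, substrate / %): 4.00: 32.6, 60.7; 8.00: 52.9, 33.5; 12.0: 63.7, 18.1; 15.0: 70.0, 11.4
- midnight (time / h: target / %, substrate / %): 2.00: 16.3, 82.0; 5.00: 34.4, 57.9; 10.0: 55.4, 30.5; 15.0: 66.4, 13.9
- autumn (time / h: target / %, substrate / %): 4.00: 26.3, 70.7; 8.00: 43.9, 44.7; 12.0: 57.8, 27.1; 15.0: 64.6, 17.3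

(each reading ± 0.5 percentage points)

- the analysis behind the earlier runs scatters by 0.5 percentage points, standard deviation

- which flask leads in amount of target, in percent of the substrate charged ("all alike" within 1.5 percentage points) (alder / ash / cedar / maple / all alike)
- how much target is there at the end, in percent of the substrate charged: alder
- how much target is there at the end, in percent of the substrate charged: ash
- how much target is there at the end, in percent of the substrate charged: cedar
- how much target is there at the end, in percent of the substrate charged: maple

Which inputs need care?

1. Partner. Autumn ends at 64.6% of target, winter at 65.6%, a gap of 1 percentage point with a scatter of 0.5 points per reading. In these runs its charge can be rough.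

2. The share. Winter reads 85.7% at 4.00 h and 78.6% at 12.0 h, so the early drift has ended by then. One reading's scatter moves the share by 0.61 points.

3. The loss of substrate, as a fraction of what stands per hour. Dawn's first interval gives 0.125 h⁻¹, and winter's middle interval gives 0.133 h⁻¹. Summing what each slice of ash's feed keeps until the end leaves 35.6% or 33.4%. That shifts ash's target by 1.8 points, more than the share's slip, so this input needs the care.

4. My numbers. Ash gets 51.3%, and I put cedar, with its portions over the same time, beside it. Alder repeats winter's recipe: 65.6%. Maple's partner arrives at 0.0917 h⁻¹ of the substrate charge, faster than winter's early use of 0.0752 h⁻¹. But the earlier runs start with partner at 0.0704 M or 0.11 M, and maple's feed starts from none, so those runs do not show maple's rate. I put maple somewhere below alder and give it no number of my own.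

The forecast names alder as leader, with alder 65.2%, ash 50%, cedar 49.3% and maple 63.5%, on the ground: “Feeding substrate therefore gains no selectivity and only lowers its concentration”.

The flasks give alder as leader: alder 64.6%, ash 50.5%, cedar 49.9%, maple 61.4%.

    partner + free catalyst → catalyst intermediate A (k = 47900 M⁻¹ h⁻¹)
    substrate + catalyst intermediate A ⇌ catalyst intermediate B (K = 17.0 M⁻¹, k = 44400 M⁻¹ h⁻¹)
    catalyst intermediate B → catalyst intermediate C (k = 181 h⁻¹)
    catalyst intermediate C → free catalyst + target (k = 1150 h⁻¹)
    target ⇌ isomer of the product (K = 0.289, k = 0.158 h⁻¹)

Ash keeps 37% of its substrate, and the share then gives 50.2% against 50.5%. Cedar's neighbour, charged with 0.026 M of substrate, keeps 30.2%, and the share gives 55.6% against 55.9%. Alder's lead over cedar, 15 points, rests in part on two undoings acting together: catalyst intermediate B into substrate + catalyst intermediate A, and isomer of the product into target. In the run without the first, the lead is −1.2 points; in the run without the second, −1.4 points.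

The data are calculated from invented constants; the scatter is artificial.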